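The constants used here stand for no real mixture; the result is computed.

The reading at 25 h comes down to how many turnovers the substrate has made by then, and I count them for this flask.

substrate 0.38 M; coupling partner 4.00 equiv; initiator 5.7 mol%; time 25 h

    initiator → 2 initiating radical (k1 = 1.40 × 10⁻⁴ h⁻¹)
    substrate + initiating radical → capped initiator + first chain carrier (k2 = 45700 L mol⁻¹ s⁻¹)
    coupling partner + first chain carrier → product + second chain carrier (k3 = 4.61 × 10⁵ L mol⁻¹ h⁻¹)
    substrate + second chain carrier → released group + first chain carrier (k4 = 1.57 × 10⁶ L mol⁻¹ h⁻¹)
    2 first chain carrier → ended chains A (k5 = 7.6 × 10⁶ L mol⁻¹ s⁻¹)
    2 second chain carrier → ended chains B (k6 = 2.8 × 10⁷ L mol⁻¹ s⁻¹)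
    coupling partner + released group ⇌ idle adduct A, settled at all times (K7 = 1.6 L mol⁻¹)
    substrate + product ⇌ idle adduct B, settled at all times (K8 = 80 L mol⁻¹)

- part of the substrate that has reacted at 25 h
- share of the unused coupling partner that is free and not bound as idle adduct A, at 25 h

- percent here means substrate units held: one ended chains A or idle adduct B counts as two
- what is said of product includes idle adduct B
- what is said of released group includes idle adduct A
- for a step with 2 of a species take k times the square, and two of it per event
- what has gone from substrate into another species counts as reacted, even if it can come back
- in an amount of product, one idle adduct B counts as one product
- run time (flask): 25 h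

The initiator starts the chains, and its half-life of 210 d is far longer than the run, so I hold its supply of radicals steady at 1.60 × 10⁻⁵ h⁻¹ of the substrate charge. Chains end at the pace they start, and the two carriers hand over to each other at equal pace. Balancing both ends of the chain at the starting charges, I find that the chain turns over 0.00787 h⁻¹ of the substrate present. Each new product then ties up a second substrate, since its binding constant times the starting substrate is 30, much more than one. Each turn therefore costs two units, and the substrate has a pseudo-first-order life of 63.5 h, which I hold through the run.

My two times are the reading time and this life. Their ratio, 0.394, is the number of turnovers: reading time over substrate life. One minus e to the minus that number gives 32.5 % reacted. One released group comes from each turn and binds coupling partner at balance, which leaves 97.2 % of the unused coupling partner free.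

The forecast gives 32.4 % and 97 %, on the ground that adduct B “binds most of the product”.

The flask gives 32.5 % and 97.0 %.

The flask stands in mid-course, with 67 % of its substrate unbound, through two things acting together, the reading at 25 h rather than at 250 h and the loss of second chain carrier to ended chains B: the later reading gives 93.6 %, and the run without that loss gives 81.2 %. Part of what has reacted is owed to the tying up as idle adduct B: the run without that tying up reads 18.0 %. Each turn then costs one unit, so the turnovers drop to 0.197, which gives 17.9 %. For the neighbour flask with 1.60 equiv of coupling partner, the same count gives 0.288 turnovers and so 25.0 %, and that flask reads 25.5 %.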